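The numbers in the tables were computed for an exercise; noise was put on by code.

My decision for this flask is to carry a ratio from Friday's run towards 12 min, not a rate.

| setting | Friday's | flask |
|---|---|---|
| X | 0.020 M | 0.020 M |
| Q | 0.020 M | 0.020 M |
| Z | 2.5 mM (held) | 2.5 mM (held) |
| E | 2 mol% | 2 mol% |
| remark | the very flask that is asked about, followed so far |  |
| time |  | 12 min |

- Friday's (time / min: X / %, Q / %, D / %): 0.250: 50.0, 49.9, 0; 0.667: 49.3, 49.8, 0.3; 1.50: 49.0, 49.8, 1.0; 4.00: 44.8, 48.9, 4.8

(standard deviation of a reading: 0.3 percentage points)

- E is single-handed; X and Q are mirror images of each other, charged as a racemate, each of them at the stated concentration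
- at the start none of Z is in solution
- an excess is the difference of the two amounts in percent of their sum
- an excess is below zero if the other one leads

1. part of the X and Q charged together that has reacted at 12 min
2. excess of D over L in the product at 12 min
3. excess of Q over X among what is left of the two at 12 min

I read the table downwards. At 1.50 min in Friday's run, X reads as having lost 1 percentage point and Q 0.2 points, against a scatter of 0.3 points, so the rows up to there say little about the two enantiomers. The D column shows a moving rate: D gains 0.7 points in 0.833 min, then 3.8 points in 2.50 min, which is faster per minute. So I carry no rate from it.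

The row at 4.00 min is the one to use: X has lost 5.2 points and Q 1.1 points. Let x and q be the parts of X and Q left, each of its own charge. Here ln x divided by ln q is 4.94; I call this ratio the selectivity factor s. If each enantiomer is lost first order in itself and the two share every other factor of the rate, the time course cancels. My reckoning is then that q is the s-th root of x at any moment, but s is loose: Q's loss of 1.1 points stands against a scatter of 0.3 points.

The forecast gives c 23%, eP 60% and eS 18%, from the same row: "so s ≈ 5, though loosely known because Q's loss is small".

The flask gives c 15.3%, eP 67.7% and eS 12.3%.

    J + E + X → E + D (k = 45000 L² mol⁻² min⁻¹)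
    J + E + Q → E + L (k = 7700 L² mol⁻² min⁻¹)
    2 E → G (k = 84.0 L mol⁻¹ min⁻¹)
    Z ⇌ J, rate k4*(csat - [J]) (kL = 1.20 min⁻¹)

The two part on how far the flask gets: the forecast has X at 31.5 percent of the X and Q together charged, and the flask holds 37.1% on that same count. With 74% of its charged X left, s gives 94.1% of the charged Q, and the flask keeps 95%. The neighbouring flask, with 5 mol% of E, goes further. It keeps 62% of its X, so s gives 90.8% of Q and c of 23.6%. That flask holds 92% of its Q, and its c is 22.9%.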